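Per minute, in fractions of the charge: between 50.0 s and 120 s the midnight run gains 0.211 /min in target, crystals counted, and running that line back gives a lag of 15.6 s.

- midnight: solid substrate 0.10 M; reagent 0.26 M; run made earlier
- flask: solid substrate 0.10 M; reagent 0.130 M; time 6.0 min

midnight run (percent of the solid substrate charged)

| time / s | target / % | crystals / % |
|---|---|---|
| 10.0 | 0.3 | 0 |
| 25.0 | 4.2 | 0 |
| 50.0 | 12.1 | 0 |
| 80.0 | 21.9 | 6.3 |
| 120 | 36.7 | 18.5 |

(each reading ± 0.5 percentage points)

* amount of target and crystals together at 6.0 min, in percent of the solid substrate charged
* concentration of dissolved substrate in solution at 6.0 min, in percent of saturation

- amounts and yields of target count crystals too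
- given per volume of solution although it is solid: solid substrate, crystals
- candidate steps: solid substrate <-> dissolved substrate; dissolved substrate + reagent -> target; crystals <-> target
- at the start none of the solid substrate is in solution
- dissolved substrate means what is dissolved; the solid is not counted in it

The bench rule takes the reagent as in excess (pseudo-first-order): the slope scales with charged reagent and stays straight. Its border is the burn, the fraction of reagent lost per fraction of substrate charge converted, which is the ratio of the charges: 0.385 at midnight, but 0.769 in the flask, twice as much.

Even at midnight the readings put the mean reagent at 90.6% of its charge over that stretch. Dividing by this gives 0.233 /min, the steady slope, the gain per minute at full midnight reagent with the solution taken to stand at a steady level.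

The reckoning here assumes that level holds in the flask. Half the reagent gives 0.116 /min, and 5.74 min after the lag that makes 66.8%. This yield implies an average reagent of 74.3%, which cuts it to 49.6%. Going round again gives 54.0%, then 52.9%, the figure committed to. The slope holds level and reaction constant in one product, so saturation is not reckoned here.

The forecast gives 68% for the yield and 75% of saturation, noting “The uncertainty is wide because the split is unresolved.” Its yield stands above the one reckoned here.

The flask gives a yield of 50.2% and stands at 73.2% of saturation.

    solid substrate ⇌ dissolved substrate, rate k1*(cs1 - [dissolved substrate]) while solid is left; crystals form when [dissolved substrate] > cs1 (solubility = 0.0680 M, k = 0.0570 /s)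
    dissolved substrate + reagent → target (k = 0.0230 /M/s)
    crystals ⇌ target, rate k3*(cs3 - [target]) while solid is left; crystals form when [target] > cs3 (solubility = 14.0 mM, k = 0.110 /s)

In the flask, half of the dissolving is done by 0.378 min, while the half-life of dissolved substrate by the reaction alone, concentrations as charged, is 3.9 min, ten times as long. Of these two steps the reaction is the rate-limiting step, and at 3.00 min dissolved substrate in the flask holds 65.2% of the charge against 28.1% as target. With 61% of the reagent left at the asked time, the steady slope, the reagent taken as the mean of charge and end, gives 53.6% for the flask. In one more flask, like this one but with 0.40 M of solid substrate, where 70.4% stays solid and 60% of the reagent remains, it gives 13.3% against 13.1% found there.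

(Readings and results are simulated on assumed constants; the scatter is artificial.)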